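**Retrosynthetic overview**

1. Target 25 ⇐ undecabenzyl ether 24 by hydrogenolysis; all five benzene rings are bought and only the two pyran rings are made.
2. Key disconnection, the pyran ring of the epicatechin half: O1–C8a (aryl ether, intramolecular SNAr on a fluorinated ring A) and C2–C1' of the catechol ring (aryl carbanion plus aldehyde), giving biaryl bromide 20 and aldehyde 8. One flask joins the fragments, sets C2 and closes the ring.
3. Enabling feature: O1 is both the oxygen on the benzylic carbon C2 and an aryl ether oxygen on C8a. C8a lies meta to the oxygens on C5 and C7 of ring A, so a fluoride there can be displaced. C2–O1 is 1,2-syn to C3–O (2,3-cis), which is the relationship a magnesium chelate of the C3-benzyloxy aldehyde delivers.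
4. 20 ⇐ Negishi coupling of the 2'-zincated epigallocatechin hexabenzyl ether (from 15) with bromo-iodo-arene 17. 15 ⇐ the same aldehyde 8 plus pyrogallol Grignard 13 by the same addition/SNAr sequence. 8 ⇐ ring A Grignard 5 plus methyl (R)-glycidate 4, the only bought stereocentre; used twice, it supplies both C3 centres, and each relays to its C2.
5. Ring order: pyran ring of the epigallocatechin half (step 9), then the biaryl bond (step 11), then the pyran ring of the epicatechin half (step 12).

Key step: step 12

Remark: the structure given fixes four stereocentres but no sense for the biaryl axis (three ortho substituents); the axis is treated as unspecified, the route does not control it, and if the atropisomers prove configurationally stable they would be separated by HPLC at 20 or at 25.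

**Route**

Step 1
Reactants: 1 5-fluorobenzene-1,3-diol
Product: 2 1,3-bis(benzyloxy)-5-fluorobenzene
Conditions: BnBr (2.2 equiv), K2CO3, DMF, 60 °C
Reagents that add atoms: benzyl bromide, BrCc1ccccc1
Why: Williamson ether synthesis, in which both phenoxides are alkylated by the benzylic bromide (SN2) and no other nucleophilic site is present.

Step 2
Reactants: 2 1,3-bis(benzyloxy)-5-fluorobenzene
Product: 3 1,5-bis(benzyloxy)-2-bromo-3-fluorobenzene
Conditions: NBS (1.0 equiv), MeCN, 0 °C → rt
Reagents that add atoms: N-bromosuccinimide, O=C1CCC(=O)N1Br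
Why: Electrophilic aromatic bromination should go para to one benzyloxy group and ortho to the other (next to the small fluorine) in preference to the hindered position between the two benzyloxy groups, as is usual for 5-substituted resorcinol diethers.

Step 3
Reactants: 3 1,5-bis(benzyloxy)-2-bromo-3-fluorobenzene; 4 methyl (R)-oxirane-2-carboxylate (methyl (R)-glycidate)
Product: 6 methyl (R)-3-[2,4-bis(benzyloxy)-6-fluorophenyl]-2-hydroxypropanoate, via aryl Grignard 5 (not isolated)
Conditions: Mg turnings, LiCl, THF, 0 °C → rt; then CuI (10 mol %), 4, THF, −40 → −20 °C; H2O work-up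
Reagents that add atoms: none
Why: Magnesium insertion followed by copper-catalysed SN2 opening of the glycidate at its unsubstituted C3 carbon, which at −40 °C should outrun attack on the ester and leaves the stereocentre of 4 untouched.

Step 4
Reactants: 6 methyl (R)-3-[2,4-bis(benzyloxy)-6-fluorophenyl]-2-hydroxypropanoate
Product: 7 methyl (R)-2-(benzyloxy)-3-[2,4-bis(benzyloxy)-6-fluorophenyl]propanoate
Conditions: BnBr, Ag2O, CH2Cl2, rt, dark
Reagents that add atoms: benzyl bromide, BrCc1ccccc1
Why: Silver-oxide-mediated O-alkylation etherifies the α-hydroxy ester without a strong base, so the α-stereocentre should not epimerise.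

Step 5
Reactants: 7 methyl (R)-2-(benzyloxy)-3-[2,4-bis(benzyloxy)-6-fluorophenyl]propanoate
Product: 8 (R)-2-(benzyloxy)-3-[2,4-bis(benzyloxy)-6-fluorophenyl]propanal
Conditions: i-Bu2AlH (1.1 equiv), CH2Cl2, −78 °C; MeOH, then aq. potassium sodium tartrate
Reagents that add atoms: none
Why: Partial ester reduction should stop at the aluminium hemiacetal, which is stabilised by chelation to the α-benzyloxy oxygen and gives the aldehyde on hydrolysis; the stereocentre is not touched and 8 is used crude.

Step 6
Reactants: 9 5-iodo-1,2,3-trimethoxybenzene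
Product: 10 5-iodobenzene-1,2,3-triol
Conditions: BBr3, CH2Cl2, −78 °C → rt; then H2O
Reagents that add atoms: none
Why: Lewis-acid ether cleavage (SN2 demethylation by bromide on the boron-complexed ether) frees the three phenols while the aryl iodide is inert.

Step 7
Reactants: 10 5-iodobenzene-1,2,3-triol
Product: 11 1,2,3-tris(benzyloxy)-5-iodobenzene
Conditions: BnBr (3.5 equiv), K2CO3, DMF, 60 °C, argon
Reagents that add atoms: benzyl bromide, BrCc1ccccc1
Why: Williamson ether synthesis on the three phenoxides, run under argon because the free pyrogallol is air-sensitive in base.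

Step 8
Reactants: 11 1,2,3-tris(benzyloxy)-5-iodobenzene
Product: 12 1,2,3-tris(benzyloxy)-4-bromo-5-iodobenzene
Conditions: NBS (1.0 equiv), MeCN–CH2Cl2, 0 °C
Reagents that add atoms: N-bromosuccinimide, O=C1CCC(=O)N1Br
Why: Electrophilic aromatic bromination at one of the two equivalent C–H positions, each ortho to one outer benzyloxy group and para to the other, which places bromine next to iodine.

Step 9
Reactants: 12 1,2,3-tris(benzyloxy)-4-bromo-5-iodobenzene; 8 (R)-2-(benzyloxy)-3-[2,4-bis(benzyloxy)-6-fluorophenyl]propanal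
Product: 15 (2R,3R)-3,5,7-tris(benzyloxy)-2-[3,4,5-tris(benzyloxy)-2-bromophenyl]chromane, via aryl Grignard 13 (not isolated), via syn-carbinol alkoxide 14 (not isolated)
Conditions: iPrMgCl·LiCl, THF, −40 °C; then 8, MgBr2·OEt2, toluene, −78 → −20 °C; then volatiles off, KOtBu, 18-crown-6, DMPU, 70 °C
Reagents that add atoms: none
Why: Iodine–magnesium exchange is selective for C–I over C–Br and the ortho-bromo Grignard is stable cold; chelation-controlled addition to 8 should set C2 syn to the C3 benzyloxy group, and the alkoxide then closes the pyran ring by intramolecular SNAr at the fluorinated carbon of ring A with retention at C2, giving the 2,3-cis chromane.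

Step 10
Reactants: 16 1,2-bis(benzyloxy)-4-bromobenzene
Product: 17 1,2-bis(benzyloxy)-4-bromo-5-iodobenzene
Conditions: NIS, CF3CO2H (cat.), MeCN, rt
Reagents that add atoms: N-iodosuccinimide, O=C1CCC(=O)N1I
Why: Electrophilic aromatic iodination para to a benzyloxy group and ortho to bromine, the usual site in 4-halo-1,2-dialkoxybenzenes.

Step 11
Reactants: 15 (2R,3R)-3,5,7-tris(benzyloxy)-2-[3,4,5-tris(benzyloxy)-2-bromophenyl]chromane; 17 1,2-bis(benzyloxy)-4-bromo-5-iodobenzene
Product: 20 (2R,3R)-3,5,7-tris(benzyloxy)-2-[2'-bromo-4,4',5,5',6-pentakis(benzyloxy)biphenyl-2-yl]chromane, via aryllithium 18 (not isolated), via arylzinc chloride 19 (not isolated)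
Conditions: n-BuLi, THF, −78 °C; ZnCl2, −78 °C → rt; then 17 (1.3 equiv), Pd2(dba)3 (2.5 mol %), SPhos (10 mol %), THF, 50 °C
Reagents that add atoms: none
Why: Bromine–lithium exchange, transmetalation to zinc and Negishi cross-coupling with a dialkylbiarylphosphine ligand that tolerates three ortho substituents; zerovalent palladium should insert into C–I of 17 well before C–Br, so the bromine needed for step 12 is kept and no stereocentre is touched.

Step 12
Reactants: 20 (2R,3R)-3,5,7-tris(benzyloxy)-2-[2'-bromo-4,4',5,5',6-pentakis(benzyloxy)biphenyl-2-yl]chromane; 8 (R)-2-(benzyloxy)-3-[2,4-bis(benzyloxy)-6-fluorophenyl]propanal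
Product: 24 undeca-O-benzyl degalloyl theasinensin F (both flavan units 2R,3R and every hydroxyl as its benzyl ether), via aryllithium 21 (not isolated), via aryl Grignard 22 (not isolated), via syn-carbinol alkoxide 23 (not isolated)
Conditions: t-BuLi (2 equiv), THF, −78 °C; MgBr2·OEt2 (2.5 equiv), −78 → −40 °C; then 8, toluene, −78 → −20 °C; then KOtBu, 18-crown-6, DMPU, 70 °C
Reagents that add atoms: none
Why: Bromine–lithium exchange and transmetalation turn 20 into aryl Grignard 22, which adds to the aldehyde carbon of 8 while magnesium bridges the carbonyl oxygen and the C3 benzyloxy oxygen in a five-membered chelate; excess KOtBu then frees the new C2 alkoxide from magnesium, and it attacks the fluorine-bearing C8a of ring A by addition–elimination through a Meisenheimer intermediate and expels fluoride. The closest known reaction types are the chelation-controlled (Cram-chelate) addition of aryl Grignard reagents to α-benzyloxy aldehydes and the alkoxide SNAr etherification of 3,5-dialkoxyfluoroarenes, here combined in one flask and run intramolecularly. The only ring closed is the pyran ring of the epicatechin half, formed at O1–C8a as a six-membered closure by ipso attack on an aromatic carbon (6-exo-trig with respect to the C8a=C8 bond). The only new stereocentre, C2, is set in the addition by 1,2-chelation control from the bought C3 centre (attack on the chelate face opposite the C4 methylene, syn product) and enters the ring with retention because the C2–O bond is never broken, so the 2,3-cis relationship results directly. The step needs chelation rather than Felkin–Anh selectivity, which the chelating benzyl ether, MgBr2 and toluene as co-solvent should secure, and ring closure through the C2 oxygen only, which is secured by the single fluorine of 8, its position meta to both benzyloxy groups of ring A and the absence of any other free hydroxyl.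

Step 13
Reactants: 24 undeca-O-benzyl degalloyl theasinensin F
Product: 25 degalloyl theasinensin F
Conditions: H2 (1 atm), Pd(OH)2/C, THF–MeOH, rt; filtration under argon
Reagents that add atoms: none
Why: Catalytic hydrogenolysis of all eleven benzyl ethers; the benzylic C2–O1 bonds of flavan-3-ols normally survive these conditions and no stereocentre is affected.

**Compound list**

1 | 5-fluorobenzene-1,3-diol | Oc1cc(O)cc(F)c1 | starting material
2 | 1,3-bis(benzyloxy)-5-fluorobenzene | Fc1cc(OCc2ccccc2)cc(OCc2ccccc2)c1 | intermediate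
3 | 1,5-bis(benzyloxy)-2-bromo-3-fluorobenzene | Fc1cc(OCc2ccccc2)cc(OCc2ccccc2)c1Br | intermediate
4 | methyl (R)-oxirane-2-carboxylate (methyl (R)-glycidate) | COC(=O)[C@H]1CO1 | starting material
5 | [2,4-bis(benzyloxy)-6-fluorophenyl]magnesium bromide | Fc1cc(OCc2ccccc2)cc(OCc2ccccc2)c1[Mg]Br | intermediate
6 | methyl (R)-3-[2,4-bis(benzyloxy)-6-fluorophenyl]-2-hydroxypropanoate | COC(=O)[C@H](O)Cc1c(F)cc(OCc2ccccc2)cc1OCc1ccccc1 | intermediate
7 | methyl (R)-2-(benzyloxy)-3-[2,4-bis(benzyloxy)-6-fluorophenyl]propanoate | COC(=O)[C@H](OCc1ccccc1)Cc1c(F)cc(OCc2ccccc2)cc1OCc1ccccc1 | intermediate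
8 | (R)-2-(benzyloxy)-3-[2,4-bis(benzyloxy)-6-fluorophenyl]propanal | O=C[C@H](OCc1ccccc1)Cc1c(F)cc(OCc2ccccc2)cc1OCc1ccccc1 | intermediate
9 | 5-iodo-1,2,3-trimethoxybenzene | COc1cc(I)cc(OC)c1OC | starting material
10 | 5-iodobenzene-1,2,3-triol | Oc1cc(I)cc(O)c1O | intermediate
11 | 1,2,3-tris(benzyloxy)-5-iodobenzene | Ic1cc(OCc2ccccc2)c(OCc2ccccc2)c(OCc2ccccc2)c1 | intermediate
12 | 1,2,3-tris(benzyloxy)-4-bromo-5-iodobenzene | Ic1cc(OCc2ccccc2)c(OCc2ccccc2)c(OCc2ccccc2)c1Br | intermediate
13 | [3,4,5-tris(benzyloxy)-2-bromophenyl]magnesium chloride | Cl[Mg]c1cc(OCc2ccccc2)c(OCc2ccccc2)c(OCc2ccccc2)c1Br | intermediate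
14 | (1R,2R)-2-(benzyloxy)-3-[2,4-bis(benzyloxy)-6-fluorophenyl]-1-[3,4,5-tris(benzyloxy)-2-bromophenyl]propan-1-ol (present in the flask as its alkoxide) | O[C@H](c1cc(OCc2ccccc2)c(OCc2ccccc2)c(OCc2ccccc2)c1Br)[C@H](OCc1ccccc1)Cc1c(F)cc(OCc2ccccc2)cc1OCc1ccccc1 | intermediate
15 | (2R,3R)-3,5,7-tris(benzyloxy)-2-[3,4,5-tris(benzyloxy)-2-bromophenyl]chromane (2'-bromo-hexa-O-benzyl-epigallocatechin) | Brc1c([C@H]3Oc4cc(OCc5ccccc5)cc(OCc5ccccc5)c4C[C@H]3OCc6ccccc6)cc(OCc5ccccc5)c(OCc5ccccc5)c1OCc5ccccc5 | intermediate
16 | 1,2-bis(benzyloxy)-4-bromobenzene | Brc1ccc(OCc2ccccc2)c(OCc2ccccc2)c1 | starting material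
17 | 1,2-bis(benzyloxy)-4-bromo-5-iodobenzene | Brc1cc(OCc2ccccc2)c(OCc2ccccc2)cc1I | intermediate
18 | aryllithium from 15 (lithium in place of the 2'-bromine) | [Li]c1c([C@H]3Oc4cc(OCc5ccccc5)cc(OCc5ccccc5)c4C[C@H]3OCc6ccccc6)cc(OCc5ccccc5)c(OCc5ccccc5)c1OCc5ccccc5 | intermediate
19 | arylzinc chloride from 18 (ZnCl in place of the 2'-bromine of 15) | Cl[Zn]c1c([C@H]3Oc4cc(OCc5ccccc5)cc(OCc5ccccc5)c4C[C@H]3OCc6ccccc6)cc(OCc5ccccc5)c(OCc5ccccc5)c1OCc5ccccc5 | intermediate
20 | (2R,3R)-3,5,7-tris(benzyloxy)-2-[2'-bromo-4,4',5,5',6-pentakis(benzyloxy)biphenyl-2-yl]chromane | Brc1cc(OCc5ccccc5)c(OCc5ccccc5)cc1-c1c([C@H]3Oc4cc(OCc5ccccc5)cc(OCc5ccccc5)c4C[C@H]3OCc6ccccc6)cc(OCc5ccccc5)c(OCc5ccccc5)c1OCc5ccccc5 | intermediate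
21 | aryllithium from 20 (lithium in place of bromine on the catechol ring) | [Li]c1cc(OCc5ccccc5)c(OCc5ccccc5)cc1-c1c([C@H]3Oc4cc(OCc5ccccc5)cc(OCc5ccccc5)c4C[C@H]3OCc6ccccc6)cc(OCc5ccccc5)c(OCc5ccccc5)c1OCc5ccccc5 | intermediate
22 | arylmagnesium bromide from 21 (MgBr on the catechol ring) | Br[Mg]c1cc(OCc5ccccc5)c(OCc5ccccc5)cc1-c1c([C@H]3Oc4cc(OCc5ccccc5)cc(OCc5ccccc5)c4C[C@H]3OCc6ccccc6)cc(OCc5ccccc5)c(OCc5ccccc5)c1OCc5ccccc5 | intermediate
23 | (1R,2R)-carbinol, the seco form of 24 with free C2 hydroxyl and fluorine on C8a of ring A (present in the flask as its alkoxide) | O[C@H](c1cc(OCc5ccccc5)c(OCc5ccccc5)cc1-c1c([C@H]3Oc4cc(OCc5ccccc5)cc(OCc5ccccc5)c4C[C@H]3OCc6ccccc6)cc(OCc5ccccc5)c(OCc5ccccc5)c1OCc5ccccc5)[C@H](OCc5ccccc5)Cc1c(F)cc(OCc5ccccc5)cc1OCc1ccccc1 | intermediate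
24 | undeca-O-benzyl degalloyl theasinensin F | C(c1ccccc1)Oc1cc(OCc5ccccc5)c2c(c1)O[C@H](c1cc(OCc5ccccc5)c(OCc5ccccc5)cc1-c1c([C@H]3Oc4cc(OCc5ccccc5)cc(OCc5ccccc5)c4C[C@H]3OCc6ccccc6)cc(OCc5ccccc5)c(OCc5ccccc5)c1OCc5ccccc5)[C@H](OCc5ccccc5)C2 | intermediate
25 | degalloyl theasinensin F | Oc1cc(O)c2c(c1)O[C@H](c1cc(O)c(O)cc1-c1c([C@H]3Oc4cc(O)cc(O)c4C[C@H]3O)cc(O)c(O)c1O)[C@H](O)C2 | target

**Step count and risks**

Total step count: 13. Longest linear sequence: 9 steps (steps 1, 2, 3, 4, 5, 9, 11, 12, 13).

Step 12 is the most likely to fail. The hindered aryl Grignard may deprotonate the enolisable aldehyde instead of adding. The Felkin–Anh pathway may compete with chelation and erode facial selectivity at C2. Fluoride displacement may also be slow while the alkoxide is still bound to magnesium, and hydride transfer to residual aldehyde could epimerise C2. The fallback sets out from ester 7 and bromide 20 and comes back to the route at 24. Ester 7 would be treated with MeNH(OMe)·HCl and iPrMgCl (THF, −20 °C) to give the Weinreb amide F1. Aryllithium 21, made from 20 as in step 12, would be acylated by F1 (THF, −78 °C, Weinreb ketone synthesis) to give the aryl ketone F2. Noyori asymmetric transfer hydrogenation with RuCl[(S,S)-TsDPEN](p-cymene) in HCO2H–Et3N would then set the carbinol centre by catalyst control; this catalyst enantiomer is the one expected, by analogy with aryl alkyl ketones, to deliver the (1R) alcohol, which is also the Felkin–Anh product. That gives 23 as an isolated alcohol, and KN(SiMe3)2 with 18-crown-6 in THF at 60 °C would close it to 24.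

Step 9 runs the same sequence on the pyrogallol ring and carries the same two risks: loss of facial selectivity in the addition and failure of the magnesium-bound alkoxide to cyclise. In addition, the ortho-bromo Grignard can eliminate to an aryne if the exchange or addition is run too warm. The fallback sets out from 14 and comes back at 15. The addition would be quenched cold and 14 isolated as a mixture of C1 epimers. Dess–Martin oxidation would converge both epimers on the α-benzyloxy ketone F3. Reduction with K[s-Bu3BH] in THF at −78 °C (non-chelating, Felkin–Anh control by the α-benzyloxy group) should return 14 as the syn alcohol, which would be closed with KOtBu and 18-crown-6 in DMPU to 15.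

Step 11 may suffer from slow transmetalation and reductive elimination at the doubly ortho-substituted arylzinc, from protonation of the organometallic, and from loss of iodide-over-bromide selectivity leading to further arylation. The fallback sets out from 15 and comes back at 20. Bromine–lithium exchange on 15 (n-BuLi, THF, −78 °C) and a quench with 2-isopropoxy-4,4,5,5-tetramethyl-1,3,2-dioxaborolane would give the pinacol boronate F4, an isolable nucleophile that can be purified. Suzuki–Miyaura coupling of F4 with 17 (Pd(OAc)2, SPhos, K3PO4, toluene–H2O, 80 °C), again at the iodide, would give 20.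

**Further compounds**

F1 | step 12 | (R)-2-(benzyloxy)-3-[2,4-bis(benzyloxy)-6-fluorophenyl]-N-methoxy-N-methylpropanamide | CON(C)C(=O)[C@H](OCc1ccccc1)Cc1c(F)cc(OCc2ccccc2)cc1OCc1ccccc1
F2 | step 12 | (R)-α-benzyloxy aryl ketone, the C2-oxo form of 23 | O=C(c1cc(OCc5ccccc5)c(OCc5ccccc5)cc1-c1c([C@H]3Oc4cc(OCc5ccccc5)cc(OCc5ccccc5)c4C[C@H]3OCc6ccccc6)cc(OCc5ccccc5)c(OCc5ccccc5)c1OCc5ccccc5)[C@H](OCc5ccccc5)Cc1c(F)cc(OCc5ccccc5)cc1OCc1ccccc1
F3 | step 9 | (R)-2-(benzyloxy)-3-[2,4-bis(benzyloxy)-6-fluorophenyl]-1-[3,4,5-tris(benzyloxy)-2-bromophenyl]propan-1-one | O=C(c1cc(OCc2ccccc2)c(OCc2ccccc2)c(OCc2ccccc2)c1Br)[C@H](OCc1ccccc1)Cc1c(F)cc(OCc2ccccc2)cc1OCc1ccccc1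
F4 | step 11 | pinacol boronate of 15 (4,4,5,5-tetramethyl-1,3,2-dioxaborolan-2-yl in place of the 2'-bromine) | CC1(C)OB(OC1(C)C)c1c([C@H]3Oc4cc(OCc5ccccc5)cc(OCc5ccccc5)c4C[C@H]3OCc6ccccc6)cc(OCc5ccccc5)c(OCc5ccccc5)c1OCc5ccccc5
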